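(The numbers belong to no real substance; the rest is arithmetic.)

Product cannot pass 95.0% of the substrate charged, since each product takes one partner and the 0.0950 M of partner is less than the 0.10 M of substrate; partner is the limiting reagent by charge. The end state stands lower, though, and I find it by keeping books.

all flasks: substrate 0.10 M; partner 0.0950 M; time 6.0 h

| run | temperature |
|---|---|
| Wednesday's | 45 °C |
| Saturday's | 25 °C |
| Thursday's | 65 °C |

- the best flask by amount of product, in percent of the substrate charged; "all alike" if 1.5 percentage points covers them all (Wednesday's / Saturday's / Thursday's / all alike)
- amount of product at the end, in percent of the substrate charged, Wednesday's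
- amount of product at the end, in percent of the substrate charged, Saturday's
- amount of product at the end, in percent of the substrate charged, Thursday's

- all constants are for 25 °C and move with temperature by the activation energies and enthalpies

    substrate → intermediate A (k1 = 2.82 × 10⁻⁵ s⁻¹, Ea1 = 106 kJ mol⁻¹)
    substrate ⇌ intermediate B (K2 = 1.6, k2 = 7.95 × 10⁻⁵ s⁻¹, Ea2 = 96.0 kJ mol⁻¹, ΔH2 = −44.0 kJ mol⁻¹)
    intermediate A → intermediate C (k3 = 7.35 × 10⁻⁴ s⁻¹, Ea3 = 92.0 kJ mol⁻¹)
    intermediate A ⇌ intermediate D (K4 = 0.83, k4 = 2.70 × 10⁻⁴ s⁻¹, Ea4 = 93.0 kJ mol⁻¹, ΔH4 = 7.00 kJ mol⁻¹)
    partner + intermediate C ⇌ product (K5 = 6.6 M⁻¹, k5 = 2.08 × 10⁻⁴ M⁻¹ s⁻¹, Ea5 = 72.0 kJ mol⁻¹, ΔH5 = −19.0 kJ mol⁻¹)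
    (constants at 25 °C)

Substrate passes one way into intermediate A and back and forth into intermediate B. Intermediate A passes one way into intermediate C and back and forth into intermediate D. Intermediate C joins partner, reversibly, to give product. Each mole of substrate stands as one of these species or as product, and each mole of partner is either free or in product.

The way from intermediate A to intermediate C has no return, so the entries before intermediate C drain and, given time, the books close on two lines: c(intermediate C) = 0.10 M − c(product) and c(partner) = 0.0950 M − c(product). I put these into the equilibrium of the last step, which gives a quadratic in c(product). The constant of that step is 4.08 M⁻¹ at Wednesday's temperature, so the smaller root, as a share of the substrate charged, is 22.8%. I call this share the ceiling: the product at which the closed books balance.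

The same reckoning gives 30.0% for Saturday's, with 6.6 M⁻¹, and, with 2.67 M⁻¹ for Thursday's, 17.2% there. So the ceiling of the hottest flask is lower than the other two.

Next I ask how fast each flask approaches its ceiling, and I count lifetimes over the 6.0 h. The feed count takes substrate and intermediate B as balanced and multiplies the first step's constant, shared over that pool, by the time. The relaxation count multiplies the last step's forward constant with charged partner, plus its reverse constant, by the time.

For Wednesday's these counts are 5.88 and 9.49. For Thursday's they are 80.1 and 65.6. Each of these counts is more than one lifetime, so I take both flasks to be under thermodynamic control, and I expect Wednesday's slightly under 22.8% and Thursday's at 17.2%.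

Saturday's feed count is 0.234, less than one lifetime, so I expect its books to stay open under kinetic control, below 30.0%. I commit to no figure there, but with that count I name Wednesday's best, whose ceiling stands higher than Thursday's.

The forecast also names Wednesday's, with 22.6%, and gives 4.5% for Saturday's and 17.2% for Thursday's. Of Wednesday's it says: “so the flask is essentially at equilibrium”. It commits to a Saturday's figure where I did not.

The flasks give 22.6% for Wednesday's, 4.35% for Saturday's and 17.2% for Thursday's, so Wednesday's is best.

The order holds at this hour but not later: after 60.0 h Saturday's stands at 26.8%, more than Wednesday's 22.8%, and still under its ceiling of 30.0%. The neighbour of Wednesday's charged with 0.38 M of partner keeps the constant 4.08 M⁻¹, and its substrate is down to 0.23%. The same quadratic with that charge lifts the ceiling from 22.8% to 56.8%, and that flask holds 56.5% of product.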